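**Retrosynthetic overview**
1. Target 20 comes from biaryl tetrol 19 by a twofold Teuber oxidation (each resorcinol ring becomes a 2-hydroxy-1,4-quinone); 19 comes from 18 by ether cleavage.
2. Key bond (the tetra-ortho-substituted aryl–aryl bond): 18 from a palladium-catalysed C4–H arylation of the free resorcinol 17 (ring A) with the hindered aryl bromide 16 (ring B).
3. 16 and 17 come from bibenzyls 15 and 12, each made by 9-BBN hydroboration / B-alkyl Suzuki coupling of styrene 13 or 2-methoxystyrene 10 with the common bromide 6.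
4. 6 comes from resorcinol by O-isopropylation, C2 lithiation–methylation and iridium-catalysed C5–H borylation / bromodeboronation; 10 comes from 2-bromophenol and CH2=CHMgBr.
5. Ring order: no ring is built; all four benzene rings are bought, and the two quinone rings are unveiled together in the last step.

Assumption: the SMILES has no stereocentre and does not define the sense of the hindered biaryl axis, so nothing stereochemical has to be set and the compound is made without axial control.

**Route**

Step 1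
Reactants: 1 resorcinol (benzene-1,3-diol)
Product: 2 1,3-di(propan-2-yloxy)benzene
Conditions: 2-bromopropane (3 equiv), K2CO3 (3 equiv), DMF, 80 °C
Reagents that add atoms: 2-bromopropane, CC(C)Br
Why: Williamson O-alkylation of both phenols gives isopropyl ethers that survive organolithiums, boranes, palladium and NBS and are later cleaved by BCl3 without loss of an aryl methyl ether.

Step 2
Reactants: 2 1,3-di(propan-2-yloxy)benzene
Product: 4 2-methyl-1,3-di(propan-2-yloxy)benzene, via aryllithium 3 (not isolated)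
Conditions: n-BuLi (1.2 equiv), TMEDA, THF, 0 °C to rt; then MeI, 0 °C to rt
Reagents that add atoms: iodomethane, CI; n-butyllithium, [Li]CCCC (lithium of intermediate 3 only)
Why: Directed ortho-metalation takes place only at C2, the C–H flanked and chelated by both alkoxy groups, and the aryllithium is methylated by MeI.

Step 3
Reactants: 4 2-methyl-1,3-di(propan-2-yloxy)benzene
Product: 6 5-bromo-2-methyl-1,3-di(propan-2-yloxy)benzene, via arylboronic ester 5 (not isolated)
Conditions: [Ir(OMe)(cod)]2 (1.5 mol %), 4,4'-di-tert-butyl-2,2'-bipyridine (3 mol %), B2pin2 (1.0 equiv), THF, 80 °C; evaporate; CuBr2 (3 equiv), MeOH/H2O 1:1, 80 °C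
Reagents that add atoms: copper dibromide, Br[Cu]Br; bis(pinacolato)diboron, CC1(C)OB(OC1(C)C)B1OC(C)(C)C(C)(C)O1 (boryl group of intermediate 5 only)
Why: Sterically controlled iridium-catalysed C–H borylation reaches only C5, the one C–H without an ortho substituent, and copper-mediated ipso-bromodeboronation of the crude boronic ester gives the bromide in one pot.

Step 4
Reactants: 7 2-bromophenol
Product: 8 1-bromo-2-methoxybenzene
Conditions: MeI (1.5 equiv), K2CO3, acetone, reflux
Reagents that add atoms: iodomethane, CI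
Why: Williamson methylation of the phenoxide installs the side-chain methoxy group that is kept to the end.

Step 5
Reactants: 8 1-bromo-2-methoxybenzene; 9 vinylmagnesium bromide (CH2=CHMgBr, 1.0 M in THF)
Product: 10 1-ethenyl-2-methoxybenzene
Conditions: PdCl2(dppf) (2 mol %), THF, 50 °C
Reagents that add atoms: none
Why: Kumada–Corriu coupling of an aryl bromide with a vinyl Grignard reagent is fast under PdCl2(dppf) and the methoxy group is inert.

Step 6
Reactants: 10 1-ethenyl-2-methoxybenzene; 6 5-bromo-2-methyl-1,3-di(propan-2-yloxy)benzene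
Product: 12 5-[2-(2-methoxyphenyl)ethyl]-2-methyl-1,3-di(propan-2-yloxy)benzene, via alkylborane 11 (not isolated)
Conditions: 10 (1.3 equiv), 9-BBN (0.5 M in THF), 0 °C to rt; then 6, PdCl2(dppf) (3 mol %), aq K3PO4 (3 M), DMF, 60 °C
Reagents that add atoms: 9-borabicyclo[3.3.1]nonane, B1C2CCCC1CCC2 (heavy atoms stay in intermediate 11 only)
Why: Anti-Markovnikov hydroboration of the styrene followed by B-alkyl Suzuki–Miyaura coupling forms the aryl–CH2 bond, with the dppf ligand suppressing β-hydride elimination.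

Step 7
Reactants: 13 styrene; 6 5-bromo-2-methyl-1,3-di(propan-2-yloxy)benzene
Product: 15 2-methyl-5-(2-phenylethyl)-1,3-di(propan-2-yloxy)benzene, via alkylborane 14 (not isolated)
Conditions: 13 (1.3 equiv), 9-BBN (0.5 M in THF), 0 °C to rt; then 6, PdCl2(dppf) (3 mol %), aq K3PO4 (3 M), DMF, 60 °C
Reagents that add atoms: 9-borabicyclo[3.3.1]nonane, B1C2CCCC1CCC2 (heavy atoms stay in intermediate 14 only)
Why: The same hydroboration / B-alkyl Suzuki–Miyaura sequence as in step 6 delivers the second bibenzyl.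

Step 8
Reactants: 15 2-methyl-5-(2-phenylethyl)-1,3-di(propan-2-yloxy)benzene
Product: 16 1-bromo-3-methyl-6-(2-phenylethyl)-2,4-di(propan-2-yloxy)benzene
Conditions: NBS (1.0 equiv), MeCN, 0 °C, dark
Reagents that add atoms: N-bromosuccinimide, O=C1CCC(=O)N1Br
Why: Electrophilic aromatic bromination goes to the position ortho to one alkoxy group and para to the other, the pendant phenyl ring is unactivated, and one equivalent at 0 °C stops at the monobromide (the two open positions are equivalent).

Step 9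
Reactants: 12 5-[2-(2-methoxyphenyl)ethyl]-2-methyl-1,3-di(propan-2-yloxy)benzene
Product: 17 5-[2-(2-methoxyphenyl)ethyl]-2-methylbenzene-1,3-diol
Conditions: BCl3 (1.0 M in CH2Cl2, 4 equiv), CH2Cl2, −78 to 0 °C; H2O
Reagents that add atoms: none
Why: BCl3 cleaves secondary-alkyl aryl ethers (loss of 2-chloropropane) at or below 0 °C, while the aryl methyl ether is inert under these conditions.

Step 10
Reactants: 17 5-[2-(2-methoxyphenyl)ethyl]-2-methylbenzene-1,3-diol (1.5 equiv); 16 1-bromo-3-methyl-6-(2-phenylethyl)-2,4-di(propan-2-yloxy)benzene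
Product: 18 6-[2-(2-methoxyphenyl)ethyl]-3,3'-dimethyl-6'-(2-phenylethyl)-2',4'-di(propan-2-yloxy)-[1,1'-biphenyl]-2,4-diol
Conditions: Pd2(dba)3 (2.5 mol %), SPhos (10 mol %), anhydrous K3PO4 (3 equiv), toluene, 110 °C, argon
Reagents that add atoms: none
Why: Proposed new method: a palladium-catalysed C4–H arylation of an unprotected resorcinol by a di-ortho-substituted aryl bromide, in which oxidative addition of 16 to zerovalent palladium gives a divalent arylpalladium bromide, the potassium resorcinolate of 17 displaces bromide, the O-bound phenoxide slips to its C4-bound cyclohexadienone (oxa-π-benzyl) form, C–C reductive elimination occurs at this sp3-like carbon (which eases the tetra-ortho congestion of a normal biaryl elimination) and tautomerisation rearomatises the ring; the dicyclohexylbiarylphosphine and the tight potassium ion pair in toluene disfavour C–O reductive elimination, the two nucleophilic positions of 17 are equivalent, and the excess of 17 limits double arylation; the closest known reaction type is the palladium-catalysed α-arylation of enolates, together with the ortho-arylation and arylative dearomatisation of phenols and naphthols by aryl halides; no stereocentre is formed.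

Step 11
Reactants: 18 6-[2-(2-methoxyphenyl)ethyl]-3,3'-dimethyl-6'-(2-phenylethyl)-2',4'-di(propan-2-yloxy)-[1,1'-biphenyl]-2,4-diol
Product: 19 6-[2-(2-methoxyphenyl)ethyl]-3,3'-dimethyl-6'-(2-phenylethyl)-[1,1'-biphenyl]-2,2',4,4'-tetrol
Conditions: BCl3 (1.0 M in CH2Cl2, 8 equiv), CH2Cl2, −78 °C to rt; H2O
Reagents that add atoms: none
Why: The same selective BCl3 de-isopropylation as in step 9 frees the two phenols of ring B and leaves the side-chain methyl ether.

Step 12
Reactants: 19 6-[2-(2-methoxyphenyl)ethyl]-3,3'-dimethyl-6'-(2-phenylethyl)-[1,1'-biphenyl]-2,2',4,4'-tetrol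
Product: 20 2-hydroxy-5-[4-hydroxy-5-methyl-3,6-dioxo-2-(2-phenylethyl)cyclohexa-1,4-dien-1-yl]-6-[2-(2-methoxyphenyl)ethyl]-3-methylcyclohexa-2,5-diene-1,4-dione (CNP0202346.0)
Conditions: K2[ON(SO3)2] (5 equiv), aq KH2PO4 (pH 6), acetone, 0 °C to rt
Reagents that add atoms: dipotassium nitrosodisulfonate, [K+].[K+].[O]N(S(=O)(=O)[O-])S(=O)(=O)[O-]
Why: Teuber oxidation: each resorcinol ring has exactly one free position, para to one hydroxyl, so two nitroxyl radicals per ring give the para-quinone and leave the other hydroxyl as the 2-hydroxy group; the anisole and phenyl rings are not oxidised.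

**Compound list**
1 | resorcinol (benzene-1,3-diol) | Oc1cccc(O)c1 | starting material
2 | 1,3-di(propan-2-yloxy)benzene | CC(C)Oc1cccc(OC(C)C)c1 | intermediate
3 | [2,6-di(propan-2-yloxy)phenyl]lithium | [Li]c1c(OC(C)C)cccc1OC(C)C | intermediate (not isolated)
4 | 2-methyl-1,3-di(propan-2-yloxy)benzene | Cc1c(OC(C)C)cccc1OC(C)C | intermediate
5 | 4,4,5,5-tetramethyl-2-[4-methyl-3,5-di(propan-2-yloxy)phenyl]-1,3,2-dioxaborolane | Cc1c(OC(C)C)cc(cc1OC(C)C)B1OC(C)(C)C(C)(C)O1 | intermediate (not isolated)
6 | 5-bromo-2-methyl-1,3-di(propan-2-yloxy)benzene | Cc1c(OC(C)C)cc(Br)cc1OC(C)C | intermediate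
7 | 2-bromophenol | Oc1ccccc1Br | starting material
8 | 1-bromo-2-methoxybenzene | COc1ccccc1Br | intermediate
9 | vinylmagnesium bromide | C=C[Mg]Br | starting material
10 | 1-ethenyl-2-methoxybenzene | COc1ccccc1C=C | intermediate
11 | 9-[2-(2-methoxyphenyl)ethyl]-9-borabicyclo[3.3.1]nonane | COc1ccccc1CCB1C2CCCC1CCC2 | intermediate (not isolated)
12 | 5-[2-(2-methoxyphenyl)ethyl]-2-methyl-1,3-di(propan-2-yloxy)benzene | COc1ccccc1CCc1cc(OC(C)C)c(C)c(OC(C)C)c1 | intermediate
13 | styrene | C=Cc1ccccc1 | starting material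
14 | 9-(2-phenylethyl)-9-borabicyclo[3.3.1]nonane | C(Cc1ccccc1)B1C2CCCC1CCC2 | intermediate (not isolated)
15 | 2-methyl-5-(2-phenylethyl)-1,3-di(propan-2-yloxy)benzene | Cc1c(OC(C)C)cc(CCc2ccccc2)cc1OC(C)C | intermediate
16 | 1-bromo-3-methyl-6-(2-phenylethyl)-2,4-di(propan-2-yloxy)benzene | Cc1c(OC(C)C)cc(CCc2ccccc2)c(Br)c1OC(C)C | intermediate
17 | 5-[2-(2-methoxyphenyl)ethyl]-2-methylbenzene-1,3-diol | COc1ccccc1CCc1cc(O)c(C)c(O)c1 | intermediate
18 | 6-[2-(2-methoxyphenyl)ethyl]-3,3'-dimethyl-6'-(2-phenylethyl)-2',4'-di(propan-2-yloxy)-[1,1'-biphenyl]-2,4-diol | COc1ccccc1CCc1cc(O)c(C)c(O)c1-c1c(CCc2ccccc2)cc(OC(C)C)c(C)c1OC(C)C | intermediate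
19 | 6-[2-(2-methoxyphenyl)ethyl]-3,3'-dimethyl-6'-(2-phenylethyl)-[1,1'-biphenyl]-2,2',4,4'-tetrol | COc1ccccc1CCc1cc(O)c(C)c(O)c1-c1c(CCc2ccccc2)cc(O)c(C)c1O | intermediate
20 | 2-hydroxy-5-[4-hydroxy-5-methyl-3,6-dioxo-2-(2-phenylethyl)cyclohexa-1,4-dien-1-yl]-6-[2-(2-methoxyphenyl)ethyl]-3-methylcyclohexa-2,5-diene-1,4-dione | COc1ccccc1CCC1=C(C2=C(CCc3ccccc3)C(=O)C(O)=C(C)C2=O)C(=O)C(C)=C(O)C1=O | target

**Step count and risks**
Total step count: 12. Longest linear sequence: 8 (steps 1, 2, 3, 6, 9, 10, 11, 12; the branch through steps 7 and 8 is equally long).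

Step 10 (the proposed new C–H arylation) may give O-arylation, low conversion or double arylation. The fallback uses known chemistry, sets out from 12 and 16 and comes back at 19. Compound 12 is not deprotected but brominated with NBS (1.0 equiv, MeCN, 0 °C; the dialkoxy ring is far more reactive than the anisole ring) to give 1-bromo-6-[2-(2-methoxyphenyl)ethyl]-3-methyl-2,4-di(propan-2-yloxy)benzene F1. Bromide 16 is treated with n-BuLi (THF, −78 °C) to give [3-methyl-6-(2-phenylethyl)-2,4-di(propan-2-yloxy)phenyl]lithium F2, which ZnCl2 converts into chlorido[3-methyl-6-(2-phenylethyl)-2,4-di(propan-2-yloxy)phenyl]zinc F3. Negishi coupling of this arylzinc with F1 (Pd2(dba)3, RuPhos, THF/NMP, 70 °C, a system established for tetra-ortho-substituted biaryls) gives 6-[2-(2-methoxyphenyl)ethyl]-3,3'-dimethyl-6'-(2-phenylethyl)-2,2',4,4'-tetra(propan-2-yloxy)-1,1'-biphenyl F4. BCl3 (CH2Cl2, −78 °C to rt) then removes all four isopropyl groups to give 19.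

Step 12 (the twofold Teuber oxidation on a hindered biaryl) may stop at the mono-quinone or over-oxidise. The fallback sets out from 19 and comes back at 20, and puts the oxygen in through carbon. A double Vilsmeier–Haack formylation (POCl3, DMF, MeCN, 0 °C to rt, aqueous work-up) at the only free position of each resorcinol ring gives 2,2',4,4'-tetrahydroxy-6-[2-(2-methoxyphenyl)ethyl]-3,3'-dimethyl-6'-(2-phenylethyl)-[1,1'-biphenyl]-5,5'-dicarbaldehyde F5. Dakin oxidation (H2O2, aq NaOH, 0 °C) converts both formyl groups into hydroxyls with loss of formate and gives 6-[2-(2-methoxyphenyl)ethyl]-3,3'-dimethyl-6'-(2-phenylethyl)-[1,1'-biphenyl]-2,2',4,4',5,5'-hexol F6. This hexol is not isolated; air in the same basic medium oxidises each 1,2,4-triol ring to the hydroxyquinone, and acidification gives 20.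

Step 3 (one-pot borylation / bromodeboronation) may fail because CuBr2 can also brominate the electron-rich ring at C4. The fallback sets out from 4, comes back at 12 and 15, and bypasses 6. The sequence is stopped after the borylation and boronic ester 5 is isolated. An oxidative boron-Heck reaction of 5 (Pd(OAc)2, 2,9-dimethyl-1,10-phenanthroline, Na2CO3, O2, DMF/H2O, 50 °C) with 10 gives (E)-5-[2-(2-methoxyphenyl)ethenyl]-2-methyl-1,3-di(propan-2-yloxy)benzene F7, and with 13 it gives (E)-2-methyl-5-(2-phenylethenyl)-1,3-di(propan-2-yloxy)benzene F8. Hydrogenation of each stilbene (H2, 1 atm, Pd/C, EtOAc, rt) gives 12 and 15.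

Further compounds
F1 | step 10 | 1-bromo-6-[2-(2-methoxyphenyl)ethyl]-3-methyl-2,4-di(propan-2-yloxy)benzene | COc1ccccc1CCc1cc(OC(C)C)c(C)c(OC(C)C)c1Br
F2 | step 10 | [3-methyl-6-(2-phenylethyl)-2,4-di(propan-2-yloxy)phenyl]lithium | [Li]c1c(CCc2ccccc2)cc(OC(C)C)c(C)c1OC(C)C
F3 | step 10 | chlorido[3-methyl-6-(2-phenylethyl)-2,4-di(propan-2-yloxy)phenyl]zinc | Cl[Zn]c1c(CCc2ccccc2)cc(OC(C)C)c(C)c1OC(C)C
F4 | step 10 | 6-[2-(2-methoxyphenyl)ethyl]-3,3'-dimethyl-6'-(2-phenylethyl)-2,2',4,4'-tetra(propan-2-yloxy)-1,1'-biphenyl | COc1ccccc1CCc1cc(OC(C)C)c(C)c(OC(C)C)c1-c1c(CCc2ccccc2)cc(OC(C)C)c(C)c1OC(C)C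
F5 | step 12 | 2,2',4,4'-tetrahydroxy-6-[2-(2-methoxyphenyl)ethyl]-3,3'-dimethyl-6'-(2-phenylethyl)-[1,1'-biphenyl]-5,5'-dicarbaldehyde | COc1ccccc1CCc1c(C=O)c(O)c(C)c(O)c1-c1c(CCc2ccccc2)c(C=O)c(O)c(C)c1O
F6 | step 12 | 6-[2-(2-methoxyphenyl)ethyl]-3,3'-dimethyl-6'-(2-phenylethyl)-[1,1'-biphenyl]-2,2',4,4',5,5'-hexol | COc1ccccc1CCc1c(O)c(O)c(C)c(O)c1-c1c(CCc2ccccc2)c(O)c(O)c(C)c1O
F7 | step 3 | (E)-5-[2-(2-methoxyphenyl)ethenyl]-2-methyl-1,3-di(propan-2-yloxy)benzene | COc1ccccc1/C=C/c1cc(OC(C)C)c(C)c(OC(C)C)c1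
F8 | step 3 | (E)-2-methyl-5-(2-phenylethenyl)-1,3-di(propan-2-yloxy)benzene | Cc1c(OC(C)C)cc(/C=C/c2ccccc2)cc1OC(C)C
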